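**Plan**

1. Flavanone locants are used: the 5,7-dihydroxy half has O1, C2, C3, C4, C4a–C8a (ring C fused to ring A); the 7-methoxy half has the same locants doubly primed. The retrosynthesis cuts, in each half, O1–C8a and C4–C4a (ring A leaves as a 3,5-dioxygenated benzyne), then the two benzylic C–O bonds and C3–C3'' of the remaining succinyl core.
2. Enabling feature: in ring A the ether oxygen O1 (on C8a) and the carbonyl C4 (on C4a) are ortho and C4a is flanked by the C5 oxygen. This is the pattern in which an O-nucleophile and an acyl group add across a 3-alkoxybenzyne. O1–C2–C3–C4 is a β-oxy acyl chain, so the two aryne carbons complete the six-membered ring C.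
3. The four contiguous stereocentres are stored in a temporary bislactone, (1S,2S,5S,6S)-2,6-bis(4-methoxyphenyl)-3,7-dioxabicyclo[3.3.0]octane-4,8-dione. Its two γ-lactone rings are absent from the target; each ties the C2 oxygen of one half to the C4 carbon of the other. Its exo-aryl, cis-fused arrangement is the 2,3-cis arrangement of both flavanone rings.
4. Forward order: C3–C3'' by oxidative homocoupling of two molecules of an N-acyloxazolidinone enolate; both lactones by benzylic oxidation; one lactone opened with morpholine; ring C'' by a first aryne annulation that opens the second lactone; ring C (last ring) by a second aryne annulation onto the amide; global deprotection.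
5. Stereochemistry: C3/C3'' come from the (S)-oxazolidinone in the coupling; C2/C2'' come from substrate-controlled lactonisation (aryl exo); no bond at any stereocentre is broken afterwards.

Key step: step 13

Assumption: compound 19 is written as the open γ-hydroxy ketone; its cyclic hemiketal tautomer, if present, would give the same alkoxide in step 13.

**Route**

Step 1
Reactants: 1 3-(4-methoxyphenyl)propanoic acid; 2 (S)-4-benzyl-1,3-oxazolidin-2-one
Product: 4 (S)-4-benzyl-3-[3-(4-methoxyphenyl)propanoyl]-1,3-oxazolidin-2-one, via mixed pivalic anhydride 3 (not isolated)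
Conditions: t-BuCOCl, Et3N, THF, −20 °C; then 2, LiCl, −20 °C to rt
Reagents that add atoms: none
Why: N-acylation of the oxazolidinone by a mixed anhydride (LiCl/Et3N variant) is the standard way to load the auxiliary, and no stereocentre is formed.

Step 2
Reactants: 4 (S)-4-benzyl-3-[3-(4-methoxyphenyl)propanoyl]-1,3-oxazolidin-2-one (two molecules, one for each half of the product)
Product: 6 (2R,3R)-1,4-bis[(4S)-4-benzyl-2-oxo-1,3-oxazolidin-3-yl]-2,3-bis[(4-methoxyphenyl)methyl]butane-1,4-dione, via lithium Z-enolate 5 (not isolated)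
Conditions: LiN(i-Pr)2 (1.05 equiv), THF, −78 °C; then TiCl4 (1.1 equiv), −78 °C to 0 °C
Reagents that add atoms: a second molecule of 4 as its enolate, COc1ccc(CCC(=O)N2[C@@H](Cc3ccccc3)COC2=O)cc1
Why: Oxidative homocoupling of an N-acyloxazolidinone enolate (known for 3-arylpropanoyl imides) by one-electron oxidation with tetravalent titanium joins the α-carbons of two molecules of 4, each with loss of its α-hydrogen, on the face opposite the 4-benzyl group at each, setting C3 and C3'' as the C2-symmetric R,R pair.

Step 3
Reactants: 6 (2R,3R)-bis-imide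
Product: 7 (2R,3R)-2,3-bis[(4-methoxyphenyl)methyl]butanedioic acid
Conditions: LiOH, H2O2, THF/H2O, 0 °C; then Na2SO3; HCl to pH 2
Reagents that add atoms: hydrogen peroxide, OO
Why: Lithium hydroperoxide cleaves the exocyclic imide carbonyl selectively and without enolisation, so both stereocentres are kept and the auxiliary is released intact.

Step 4
Reactants: 7 (2R,3R)-2,3-bis[(4-methoxyphenyl)methyl]butanedioic acid
Product: 8 (1S,2S,5S,6S)-2,6-bis(4-methoxyphenyl)-3,7-dioxabicyclo[3.3.0]octane-4,8-dione
Conditions: DDQ (2.5 equiv), 1,4-dioxane, 80 °C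
Reagents that add atoms: none
Why: DDQ benzylic oxidative lactonisation (hydride abstraction from each 4-methoxybenzylic CH2, the aryl-stabilised cation trapped 5-exo by the γ-carboxylic acid) should give the bislactone; the second ring can only close cis-fused and each aryl group takes the exo position, which is also the isomer reached by re-ionisation, so the R,R core sets C2 and C2'' as S,S.

Step 5
Reactants: 8 bislactone
Product: 9 (3S,4S,5S)-3-[(S)-hydroxy(4-methoxyphenyl)methyl]-5-(4-methoxyphenyl)-4-(morpholine-4-carbonyl)oxolan-2-one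
Conditions: morpholine, AlMe3 (1.1 equiv each), CH2Cl2, 0 °C to rt; aqueous potassium sodium tartrate
Reagents that add atoms: morpholine, C1COCCN1
Why: AlMe3-mediated aminolysis of a lactone; the two lactones are homotopic (C2 axis) so either opening gives 9, the remaining monocyclic hindered lactone should react more slowly, and no stereocentre is involved (the freed hydroxyl is O1'' of the 7-methoxy half, the amide carbon is C4 of the dihydroxy half).

Step 6
Reactants: 10 3,5-dimethoxyphenol
Product: 11 3,5-dimethoxyphenyl N-isopropylcarbamate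
Conditions: i-PrNCO, Et3N (cat.), CH2Cl2, rt
Reagents that add atoms: isopropyl isocyanate, CC(C)N=C=O
Why: Carbamoylation of the phenol installs a group that directs ortho-metalation and is later removed under mild base.

Step 7
Reactants: 11 3,5-dimethoxyphenyl N-isopropylcarbamate
Product: 13 3,5-dimethoxy-2-(trimethylsilyl)phenyl N-isopropylcarbamate, via N-silyl carbamate 12 (not isolated)
Conditions: TBSOTf, TMEDA, Et2O, 0 °C to rt; n-BuLi, TMEDA, −78 °C; Me3SiCl, −78 °C to rt; aqueous NaHSO4
Reagents that add atoms: chlorotrimethylsilane, C[Si](C)(C)Cl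
Why: Carbamate-directed ortho-lithiation (N–H masked in the flask as N-silyl) should occur at the position between the carbamate and a methoxy group (the two such positions are equivalent), and the aryllithium is C-silylated.

Step 8
Reactants: 13 3,5-dimethoxy-2-(trimethylsilyl)phenyl N-isopropylcarbamate
Product: 15 3,5-dimethoxy-2-(trimethylsilyl)phenyl trifluoromethanesulfonate, via silyl phenol 14 (not isolated)
Conditions: DBU, Et2NH, MeCN, 40 °C; then PhNTf2, rt
Reagents that add atoms: N-phenylbis(trifluoromethanesulfonimide), O=S(=O)(N(c1ccccc1)S(=O)(=O)C(F)(F)F)C(F)(F)F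
Why: Base-induced loss of isopropyl isocyanate (trapped by Et2NH) frees the phenoxide, which is triflated in the same flask to give the o-silylaryl triflate aryne precursor.

Step 9
Reactants: 9 hydroxy lactone amide; 15 3,5-dimethoxy-2-(trimethylsilyl)phenyl trifluoromethanesulfonate
Product: 19 (2S,3S)-3-[(1S,2S)-1-hydroxy-1-(4-methoxyphenyl)-3-(morpholin-4-yl)-3-oxopropan-2-yl]-5,7-dimethoxy-2-(4-methoxyphenyl)chroman-4-one, via trimethylsilyl ether 16 (not isolated), via 3,5-dimethoxybenzyne 17 (not isolated), via lactol alkoxide 18 (not isolated)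
Conditions: (Me3Si)2NH, Me3SiOTf (cat.), CH2Cl2, rt, then evaporation; 15 (1.05 equiv), KF, 18-crown-6, THF, −20 °C to 0 °C; aqueous NH4Cl
Reagents that add atoms: none
Why: Proposed new method: fluoride desilylates 16 and generates 3,5-dimethoxybenzyne 17 in the same aprotic medium; the alkoxide adds to the aryne carbon remote from the flanking methoxy group, the resulting aryl anion (ortho to OMe) attacks the γ-lactone carbonyl through a six-membered transition state (6-exo-trig) to give lactol alkoxide 18, which should persist at 0 °C as the tetrahedral adduct (so the C2 oxygen it holds is not arylated) and opens to the γ-hydroxy ketone on protonation; the closest known reaction type is the aryne annulation of salicylate esters to xanthones (phenoxide addition, then intramolecular acyl substitution by the aryl anion), extended here to an aliphatic β-silyloxy lactone, and no stereocentre is touched, so the cis C2''/C3'' relation of 8 is kept.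

Step 10
Reactants: 20 3,5-bis(benzyloxy)phenol
Product: 21 3,5-bis(benzyloxy)phenyl N-isopropylcarbamate
Conditions: i-PrNCO, Et3N (cat.), CH2Cl2, rt
Reagents that add atoms: isopropyl isocyanate, CC(C)N=C=O
Why: Carbamoylation of the phenol, as in step 6.

Step 11
Reactants: 21 3,5-bis(benzyloxy)phenyl N-isopropylcarbamate
Product: 23 3,5-bis(benzyloxy)-2-(trimethylsilyl)phenyl N-isopropylcarbamate, via N-silyl carbamate 22 (not isolated)
Conditions: TBSOTf, TMEDA, Et2O, 0 °C to rt; n-BuLi, TMEDA, −78 °C; Me3SiCl, −78 °C to rt; aqueous NaHSO4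
Reagents that add atoms: chlorotrimethylsilane, C[Si](C)(C)Cl
Why: Carbamate-directed ortho-lithiation between the carbamate and a benzyloxy group (two equivalent positions) at −78 °C should outrun metalation of the benzylic CH2 groups, and the aryllithium is C-silylated.

Step 12
Reactants: 23 3,5-bis(benzyloxy)-2-(trimethylsilyl)phenyl N-isopropylcarbamate
Product: 25 3,5-bis(benzyloxy)-2-(trimethylsilyl)phenyl trifluoromethanesulfonate, via silyl phenol 24 (not isolated)
Conditions: DBU, Et2NH, MeCN, 40 °C; then PhNTf2, rt
Reagents that add atoms: N-phenylbis(trifluoromethanesulfonimide), O=S(=O)(N(c1ccccc1)S(=O)(=O)C(F)(F)F)C(F)(F)F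
Why: Carbamate cleavage and triflation of the phenoxide in one flask, as in step 8.

Step 13
Reactants: 19 hydroxy amide of the 7-methoxy-half flavanone; 25 3,5-bis(benzyloxy)-2-(trimethylsilyl)phenyl trifluoromethanesulfonate
Product: 29 (2S,2'S,3S,3'S)-5,7-bis(benzyloxy)-5',7'-dimethoxy-2,2'-bis(4-methoxyphenyl)-[3,3'-bichromane]-4,4'-dione, via trimethylsilyl ether 26 (not isolated), via 3,5-bis(benzyloxy)benzyne 27 (not isolated), via hemiaminal alkoxide 28 (not isolated)
Conditions: (Me3Si)2NH, Me3SiOTf (cat.), CH2Cl2, rt, then evaporation; 25 (2 equiv), KF, 18-crown-6, THF, 0 °C to rt; NaOAc/AcOH buffer (pH 5)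
Reagents that add atoms: none
Why: Proposed new method: fluoride removes the O-silyl group of 26 and triggers 1,2-elimination of 25 to 3,5-bis(benzyloxy)benzyne 27 in the same aprotic flask; the free C2 alkoxide adds to the aryne carbon remote from the flanking benzyloxy group (O1–C8a bond), and the aryl carbanion so formed at C4a attacks the morpholine amide carbonyl C4 to give tetrahedral alkoxide 28, which releases the C4 ketone only on buffered work-up. The closest known reaction type is the aryne annulation of salicylate esters to xanthones (phenoxide addition to an aryne, then intramolecular acyl substitution by the aryl anion); new here are an aliphatic β-silyloxy amide as the O-nucleophile/acyl-electrophile pair and fluoride desilylation as a proton-free source of the alkoxide, so that the aryl anion is not quenched before it cyclises. Ring C is closed in the C4–C4a bond-forming event as a 6-exo-trig attack of the sp2 carbanion on the amide carbonyl, the O1–C8a bond having been made intermolecularly just before. No stereocentre is created: C2 and C3 keep the configuration fixed in bislactone 8 because neither the C2–O bond nor any bond at C3 is broken, and C2''/C3'' are untouched. The step needs regioselectivity in the aryne addition, secured by the inductive effect of the 3-benzyloxy group (nucleophile to the remote carbon, negative charge next to oxygen, hence the carbonyl between O1 and the 5-oxygen), and chemoselectivity of the aryl anion for the amide carbonyl (six-membered transition state) over the C4'' ketone (seven-membered). Epimerisation of the base-sensitive cis-flavanone rings should be limited by the low steady-state concentration of alkoxide under solid KF/18-crown-6 and by the new ketone staying masked as 28 until the acidic quench.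

Step 14
Reactants: 29 protected biflavanone
Product: 30 (2S,2'S,3S,3'S)-5,5',7-trihydroxy-7'-methoxy-2,2'-bis(4-methoxyphenyl)-[3,3'-bichromane]-4,4'-dione (target CNP0184936.4)
Conditions: BCl3, C6HMe5, CH2Cl2, −78 °C to 0 °C; MeOH, then aqueous NaHCO3
Reagents that add atoms: none
Why: BCl3 with pentamethylbenzene as cation scavenger cleaves both aryl benzyl ethers at −78 °C, and on warming the chelated 5'-methoxy group next to the C4'' carbonyl is cleaved selectively (the 7''- and 4'-methoxy groups lack the chelate); no base is present, so C3/C3'' should not enolise.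

**Compound list**

1 | 3-(4-methoxyphenyl)propanoic acid | COc1ccc(CCC(=O)O)cc1 | starting material
2 | (S)-4-benzyl-1,3-oxazolidin-2-one | O=C1N[C@@H](Cc2ccccc2)CO1 | starting material
3 | mixed anhydride of 1 with pivalic acid | COc1ccc(CCC(=O)OC(=O)C(C)(C)C)cc1 | intermediate (not isolated)
4 | (S)-4-benzyl-3-[3-(4-methoxyphenyl)propanoyl]-1,3-oxazolidin-2-one | COc1ccc(CCC(=O)N2[C@@H](Cc3ccccc3)COC2=O)cc1 | intermediate
5 | lithium Z-enolate of 4 | COc1ccc(C/C=C(\[O-])N2[C@@H](Cc3ccccc3)COC2=O)cc1.[Li+] | intermediate (not isolated)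
6 | (2R,3R)-1,4-bis[(4S)-4-benzyl-2-oxo-1,3-oxazolidin-3-yl]-2,3-bis[(4-methoxyphenyl)methyl]butane-1,4-dione | O=C1OC[C@H](Cc2ccccc2)N1C(=O)[C@H](Cc1ccc(OC)cc1)[C@@H](Cc1ccc(OC)cc1)C(=O)N1[C@@H](Cc2ccccc2)COC1=O | intermediate
7 | (2R,3R)-2,3-bis[(4-methoxyphenyl)methyl]butanedioic acid | OC(=O)[C@H](Cc1ccc(OC)cc1)[C@@H](Cc1ccc(OC)cc1)C(=O)O | intermediate
8 | (1S,2S,5S,6S)-2,6-bis(4-methoxyphenyl)-3,7-dioxabicyclo[3.3.0]octane-4,8-dione | COc1ccc(cc1)[C@H]1OC(=O)[C@@H]2[C@@H](c3ccc(OC)cc3)OC(=O)[C@H]12 | intermediate
9 | (3S,4S,5S)-3-[(S)-hydroxy(4-methoxyphenyl)methyl]-5-(4-methoxyphenyl)-4-(morpholine-4-carbonyl)oxolan-2-one | COc1ccc(cc1)[C@H]1OC(=O)[C@H]([C@@H](c2ccc(OC)cc2)O)[C@@H]1C(=O)N1CCOCC1 | intermediate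
10 | 3,5-dimethoxyphenol | COc1cc(O)cc(OC)c1 | starting material
11 | 3,5-dimethoxyphenyl N-isopropylcarbamate | COc1cc(OC)cc(OC(=O)NC(C)C)c1 | intermediate
12 | 3,5-dimethoxyphenyl N-(tert-butyldimethylsilyl)-N-isopropylcarbamate | COc1cc(OC)cc(OC(=O)N(C(C)C)[Si](C)(C)C(C)(C)C)c1 | intermediate (not isolated)
13 | 3,5-dimethoxy-2-(trimethylsilyl)phenyl N-isopropylcarbamate | COc1cc(OC)c([Si](C)(C)C)c(OC(=O)NC(C)C)c1 | intermediate
14 | 3,5-dimethoxy-2-(trimethylsilyl)phenol | COc1cc(O)c([Si](C)(C)C)c(OC)c1 | intermediate (not isolated)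
15 | 3,5-dimethoxy-2-(trimethylsilyl)phenyl trifluoromethanesulfonate | COc1cc(OC)c([Si](C)(C)C)c(OS(=O)(=O)C(F)(F)F)c1 | intermediate
16 | trimethylsilyl ether of 9 | COc1ccc(cc1)[C@H]1OC(=O)[C@H]([C@@H](c2ccc(OC)cc2)O[Si](C)(C)C)[C@@H]1C(=O)N1CCOCC1 | intermediate (not isolated)
17 | 3,5-dimethoxybenzyne | COC1=CC(OC)=CC#C1 | intermediate (not isolated)
18 | potassium lactol alkoxide (cis-fused 2,3,3a,4-tetrahydro-9bH-furo[3,2-c]chromen-9b-olate formed by attack of the aryl anion on the lactone carbonyl; other stereocentres as in 9) | COc1ccc(cc1)[C@H]1O[C@]2([O-])c3c(OC)cc(OC)cc3O[C@H](c3ccc(OC)cc3)[C@@H]2[C@@H]1C(=O)N1CCOCC1.[K+] | intermediate (not isolated)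
19 | (2S,3S)-3-[(1S,2S)-1-hydroxy-1-(4-methoxyphenyl)-3-(morpholin-4-yl)-3-oxopropan-2-yl]-5,7-dimethoxy-2-(4-methoxyphenyl)chroman-4-one | COc1ccc(cc1)[C@@H](O)[C@@H](C(=O)N1CCOCC1)[C@@H]1C(=O)c2c(OC)cc(OC)cc2O[C@@H]1c1ccc(OC)cc1 | intermediate
20 | 3,5-bis(benzyloxy)phenol | Oc1cc(OCc2ccccc2)cc(OCc2ccccc2)c1 | starting material
21 | 3,5-bis(benzyloxy)phenyl N-isopropylcarbamate | CC(C)NC(=O)Oc1cc(OCc2ccccc2)cc(OCc2ccccc2)c1 | intermediate
22 | 3,5-bis(benzyloxy)phenyl N-(tert-butyldimethylsilyl)-N-isopropylcarbamate | CC(C)N(C(=O)Oc1cc(OCc2ccccc2)cc(OCc2ccccc2)c1)[Si](C)(C)C(C)(C)C | intermediate (not isolated)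
23 | 3,5-bis(benzyloxy)-2-(trimethylsilyl)phenyl N-isopropylcarbamate | CC(C)NC(=O)Oc1cc(OCc2ccccc2)cc(OCc2ccccc2)c1[Si](C)(C)C | intermediate
24 | 3,5-bis(benzyloxy)-2-(trimethylsilyl)phenol | Oc1cc(OCc2ccccc2)cc(OCc2ccccc2)c1[Si](C)(C)C | intermediate (not isolated)
25 | 3,5-bis(benzyloxy)-2-(trimethylsilyl)phenyl trifluoromethanesulfonate | C[Si](C)(C)c1c(OCc2ccccc2)cc(OCc2ccccc2)cc1OS(=O)(=O)C(F)(F)F | intermediate
26 | trimethylsilyl ether of 19 | COc1ccc(cc1)[C@@H](O[Si](C)(C)C)[C@@H](C(=O)N1CCOCC1)[C@@H]1C(=O)c2c(OC)cc(OC)cc2O[C@@H]1c1ccc(OC)cc1 | intermediate (not isolated)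
27 | 3,5-bis(benzyloxy)benzyne | C1#CC(OCc2ccccc2)=CC(OCc2ccccc2)=C1 | intermediate (not isolated)
28 | potassium hemiaminal alkoxide (29 with C4 as C(O−)(morpholin-4-yl); configuration at C4 not defined) | COc1ccc([C@H]2Oc3cc(OCc4ccccc4)cc(OCc4ccccc4)c3C([O-])(N3CCOCC3)[C@H]2[C@@H]2C(=O)c3c(OC)cc(OC)cc3O[C@@H]2c2ccc(OC)cc2)cc1.[K+] | intermediate (not isolated)
29 | (2S,2'S,3S,3'S)-5,7-bis(benzyloxy)-5',7'-dimethoxy-2,2'-bis(4-methoxyphenyl)-[3,3'-bichromane]-4,4'-dione | COc1ccc([C@H]2Oc3cc(OCc4ccccc4)cc(OCc4ccccc4)c3C(=O)[C@H]2[C@@H]2C(=O)c3c(OC)cc(OC)cc3O[C@@H]2c2ccc(OC)cc2)cc1 | intermediate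
30 | (2S,2'S,3S,3'S)-5,5',7-trihydroxy-7'-methoxy-2,2'-bis(4-methoxyphenyl)-[3,3'-bichromane]-4,4'-dione | COc1ccc([C@H]2Oc3cc(O)cc(O)c3C(=O)[C@H]2[C@@H]2C(=O)c3c(O)cc(OC)cc3O[C@@H]2c2ccc(OC)cc2)cc1 | target

Total step count: 14. Longest linear sequence: 8 steps (1, 2, 3, 4, 5, 9, 13, 14).

**Steps most likely to fail**

Step 13 (key step). The aryl anion may be protonated before it reaches the amide carbonyl, leaving a simple aryl ether. The tertiary hemiketal alkoxide form of the nucleophile may be arylated instead of the open secondary alkoxide. Alkoxide-induced enolisation at C3'' may open the cis-flavanone ring with loss of configuration. The fallback uses known chemistry, sets out from 9 and comes back at 29. Both aryl ketones are installed by aryllithium acylation before either pyranone ring exists, and both rings are then closed by intramolecular SNAr. Compound 9 is first converted into the fluoroaryl keto diol F3 as described under step 9. Commercial 5-fluororesorcinol is benzylated (BnBr, K2CO3, DMF) to 1,3-bis(benzyloxy)-5-fluorobenzene F4, brominated (NBS, MeCN) to 1,5-bis(benzyloxy)-2-bromo-3-fluorobenzene F5 and exchanged (n-BuLi, THF, −78 °C) to 2,4-bis(benzyloxy)-6-fluorophenyllithium F6. The keto diol F3 is deprotonated at both hydroxyls with LiN(SiMe3)2 at −78 °C; the C2 alkoxide should mask the hindered ketone as its lithium hemiketal. The morpholine amide is then acylated by F6 to give the diketo diol F7. KOtBu in THF at 0 °C should close both rings by displacement of the ortho-fluorides, each through a six-membered transition state, and give 29.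

Step 9. The oxygen set free by lactone opening may be arylated by a second aryne. The β-alkoxy lactone may fragment by retro-aldol reaction before the aryne is available. The aryl anion may be quenched by a proton. The fallback uses known chemistry, sets out from 9 and comes back at 19. Commercial 1-fluoro-3,5-dimethoxybenzene is brominated (NBS, MeCN) to 2-bromo-1-fluoro-3,5-dimethoxybenzene F1 and exchanged (n-BuLi, THF, −78 °C) to 2-fluoro-4,6-dimethoxyphenyllithium F2. Addition of F2 (2.2 equiv) to 9 at −78 °C deprotonates the hydroxyl and then adds to the lactone carbonyl, which is more electrophilic than the morpholine amide; work-up gives (2S,3S)-1-(2-fluoro-4,6-dimethoxyphenyl)-2,3-bis[(S)-hydroxy(4-methoxyphenyl)methyl]-4-(morpholin-4-yl)butane-1,4-dione F3. KOtBu in THF at 0 °C then closes the chromanone by SNAr; only the C2'' alkoxide reaches the fluorinated carbon through a six-membered transition state, and this should give 19.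

Step 4. Hydride abstraction from a mono-methoxy arene may be slow. The benzylic cation may lose the C3 proton (dehydrogenation to an arylidene succinate) instead of being trapped, which would erase a stereocentre. The fallback sets out from 7 and comes back at 8 and replaces hydride abstraction by radical halogenation. Wohl–Ziegler bromination (NBS, AIBN, PhCF3, 80 °C) gives (2R,3R)-2,3-bis[bromo(4-methoxyphenyl)methyl]butanedioic acid F8 as a mixture at the bromine-bearing carbons. On warming with NaHCO3 the labile 4-methoxybenzylic bromides are displaced by the neighbouring carboxylates (SN1, same exo-aryl, cis-fused preference), which should give 8.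

**Further compounds**

F1 | step 9 | 2-bromo-1-fluoro-3,5-dimethoxybenzene | COc1cc(F)c(Br)c(OC)c1
F2 | step 9 | 2-fluoro-4,6-dimethoxyphenyllithium | COc1cc(F)c([Li])c(OC)c1
F3 | step 9 | (2S,3S)-1-(2-fluoro-4,6-dimethoxyphenyl)-2,3-bis[(S)-hydroxy(4-methoxyphenyl)methyl]-4-(morpholin-4-yl)butane-1,4-dione | COc1ccc(cc1)[C@@H](O)[C@@H](C(=O)N1CCOCC1)[C@@H]([C@H](O)c1ccc(OC)cc1)C(=O)c1c(F)cc(OC)cc1OC
F4 | step 13 | 1,3-bis(benzyloxy)-5-fluorobenzene | Fc1cc(OCc2ccccc2)cc(OCc2ccccc2)c1
F5 | step 13 | 1,5-bis(benzyloxy)-2-bromo-3-fluorobenzene | Fc1cc(OCc2ccccc2)cc(OCc2ccccc2)c1Br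
F6 | step 13 | 2,4-bis(benzyloxy)-6-fluorophenyllithium | Fc1cc(OCc2ccccc2)cc(OCc2ccccc2)c1[Li]
F7 | step 13 | (2S,3S)-1-[2,4-bis(benzyloxy)-6-fluorophenyl]-4-(2-fluoro-4,6-dimethoxyphenyl)-2,3-bis[(S)-hydroxy(4-methoxyphenyl)methyl]butane-1,4-dione | COc1ccc(cc1)[C@@H](O)[C@@H](C(=O)c1c(F)cc(OCc2ccccc2)cc1OCc1ccccc1)[C@@H]([C@H](O)c1ccc(OC)cc1)C(=O)c1c(F)cc(OC)cc1OC
F8 | step 4 | (2R,3R)-2,3-bis[bromo(4-methoxyphenyl)methyl]butanedioic acid (mixture at the C–Br carbons) | OC(=O)[C@H](C(Br)c1ccc(OC)cc1)[C@@H](C(Br)c1ccc(OC)cc1)C(=O)O
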